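## The problem

The target joins two 5,7-dimethoxycoumarin units through their C8 atoms. Ring A carries a (Z)-ethenyl bridge to a quaternary carbon of a cyclohexene, and ring B sits directly on the neighbouring ring carbon. The cyclohexene is numbered here C1 (quaternary, bearing CH3 and the bridge carbon Cb), C2, C3, C4(CH3)=C5 and C6 (bonded to C8 of ring B). The only stereocentres are C1 and C6, both R and contiguous, with ring B cis to Cb and trans to the C1 methyl group.

Neither centre can be corrected later, because C1 has no hydrogen and C6–H cannot be epimerised cleanly. Both therefore have to be set in one ring-forming event that fixes their relation, and the absolute sense has to enter there too, since the obvious building blocks are achiral.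

The reagent choice is limited by the two lactones (hydroxide, hydrides, organometallics) and by the benzylic–allylic C6–H and the trisubstituted C4=C5 bond (strong acid, oxidants). The crowded Z-alkene is the less stable isomer and has to be made last under mild conditions.

The enabling feature is that C6 is a benzylic carbon flanked by the aryl oxygen on C8a of ring B and by the C4=C5 bond. The chain O–C8a–C8–C6–C1–Cb is thus a hidden chroman, the retron of an o-quinone methide [4+2] adduct with Cb as acetal carbon. An acetal carbon is one homologation away from the alkyne that gives both the Z-alkene and the bond to ring A.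

## Retrosynthesis

**18 to 17, then 14 + 16.** The Z-alkene of target 18 is taken back to alkyne 17, so that the geometry comes from a syn-addition of hydrogen in the last step. An olefination of a neopentyl aldehyde with a benzylic ylide would give E/Z mixtures, and a Diels–Alder dimerisation of a coumarinyl diene would give the E-styryl isomer. Cutting 17 at the C(sp)–C8 bond of ring A gives terminal alkyne 14 and aryl iodide 16 (Sonogashira coupling). The precursors are a chiral half with all the stereochemistry and a flat, achiral half. The forward reaction has to join a tertiary-alkyl alkyne with a di-ortho-substituted, electron-rich iodide.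

**16 to 15.** The C–I bond is cut back to C–H of 5,7-dimethoxycoumarin 15. This asks for iodination at C8 in preference to C6 and C3.

**14 to 13 to 12.** The pyranone of ring B is cut at C3=C4 and at O1–C2 (Wittig olefination with lactonisation), which leads to salicylaldehyde 13. The formyl carbon is then cut from C4a, which leads to phenol 12. Ring B is built late because the key step needs a free, electron-rich phenol with two equivalent ortho positions. A preformed hydroxycoumarin would be less nucleophilic and would offer C6 and C8 in competition. After the key step the phenol oxygen is exactly O1 and only one ortho carbon is left, so an ortho-specific formylation has no choice to make.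

**12 to 11 to 10.** The alkyne carbon is removed (one-carbon homologation of an aldehyde), which leads to lactol 11, the closed form of the hydroxy aldehyde, and from there to methyl acetal 10. The α-carbon C1 is quaternary, so this aldehyde cannot epimerise. The forward steps are an acetal hydrolysis and an Ohira–Bestmann reaction on a hindered aldehyde.

**10 to 6 + 7.** Three bonds are cut in acetal 10: C8–C6, C6–C1 and O–Cb. This opens the cyclohexene and the pyran together and removes both stereocentres, leaving dienal 6 and the symmetrical phenol 7. Neighbouring cuts, such as a Friedel–Crafts allylation with a chiral cyclohexenol or a Diels–Alder reaction of an aryl diene, either need the stereocentres beforehand or raise regiochemical and endo/exo questions. The forward reaction runs through chromene 8 and o-quinone methide 9. It must give ortho C-alkylation, cis ring fusion and one enantiomer.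

**6 to 5 to 4 to 3 to 1 + 2.** The enal is taken back through allylic alcohol 5 to ester 4. The enol ether C=C is cut to the ketone of 3 (methoxymethylene Wittig reaction), and the C2=C3 bond of 3 is cut to hexane-2,5-dione 1 and phosphonate 2. The diketone supplies C3 to C6 with both methyl groups in place. The only demand is mono-olefination of a symmetrical diketone.

## Roads not taken

**Alternative 1:** Only C8–C6 is cut. Ring B arrives complete as the 7,8-aryne released by fluoride from 5-methoxy-2-oxo-8-(trimethylsilyl)-2H-chromen-7-yl trifluoromethanesulfonate A3. The cyclohexene arrives as the tertiary allylic ether (3R,6S)-3-methoxy-3,6-dimethyl-6-{[tri(propan-2-yl)silyl]ethynyl}cyclohex-1-ene A2. The ether oxygen should add at C7, and the aryl anion at C8 should then attack the allyl terminus in a [3,3] shift. This forms C8–C6, moves the alkene to C4=C5 and leaves the oxygen behind as the 7-methoxy group, giving 8-[(1R,6S)-3,6-dimethyl-6-{[tri(propan-2-yl)silyl]ethynyl}cyclohex-2-en-1-yl]-5,7-dimethoxy-2H-chromen-2-one A1.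

- Merits: the route is convergent, ring B need not be built on the chiral fragment, the alkyne is already present, and a suprafacial shift would pass the configuration of C4 on to C6. The endgame is shorter than the chosen one by the formylation and lactonisation steps, and in this respect the road is better.
- Weak points: a hindered tertiary dialkyl ether is a poor partner for an aryne. The oxonium zwitterion has easier exits, namely proton transfer with elimination, [1,2] shifts, and ionisation of the tertiary allylic C–O bond, which would erase the chirality transfer. The new bond forms next to a quaternary carbon. Above all, A2 must be supplied as one stereoisomer with two fully substituted stereocentres in a 1,4-relation, which is harder to make than the stereodiad of the target is to create. A3 also needs its own multistep synthesis.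
- Comparison: the chosen plan sets against the shorter endgame that it creates both stereocentres from achiral material in one catalytic step.

**Alternative 2:** C1–C2 and C5–C6 are cut. The dienophile is the C3=C4 bond of 5,7-dimethoxy-2-oxo-2H-chromene-3-carbaldehyde A5 and the diene is (E)-trimethyl(2-methylbuta-1,3-dien-1-yl)silane A6. A chiral Lewis acid bound to the 1,3-dicarbonyl unit would steer the diene to one face and close the carbocycle cis-fused to the lactone. The product is (6aS,10aS)-1,3-dimethoxy-9-methyl-6-oxo-10-(trimethylsilyl)-6a,7,10,10a-tetrahydro-6H-benzo[c]chromene-6a-carbaldehyde A4, either epimer at C10. Protodesilylation with allylic shift would then place the alkene at C4=C5. The aldehyde would have to become the C1 methyl group and the lactone carbonyl the lactol carbon, at which point the road meets lactol 11.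

- Merits: the cis relation of aryl and Cb is enforced by the dienophile being part of a ring and does not depend on a transition-state preference. Two-point binding of a β-dicarbonyl dienophile is the best understood mode of Lewis acid enantiocontrol. In both respects this road is more secure than the chosen one.
- Weak points: the C5–C6 bond must form between a silyl-bearing diene terminus and C4 of the coumarin, which is peri to the 5-methoxy group and deactivated by the electron-rich ring. Three corrections of oxidation state or position at hindered carbons are needed before 11 is reached: aldehyde to methyl, allylsilane transposition and lactone to lactol.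
- Comparison: the chosen plan sets against the better stereochemical security its exact match of oxidation states. The methyl group and the acetal carbon appear as needed, and 11 is reached in six steps.

**Alternative 3:** Three bonds of the benzene ring of ring B are cut (C8–C8a, C7–C6 and C8a–C4a). Heating 3-methoxycyclobut-2-en-1-one A9 with the siloxyalkyne tert-butyl{[(1S,2R)-1,4-dimethyl-2-({[tri(propan-2-yl)silyl]oxy}ethynyl)cyclohex-3-en-1-yl]methoxy}dimethylsilane A8 should lead through a vinylketene, [2+2] addition, four-electron opening and six-electron closure. The product is 2-[(1R,6S)-6-({[tert-butyl(dimethyl)silyl]oxy}methyl)-3,6-dimethylcyclohex-2-en-1-yl]-5-methoxy-3-{[tri(propan-2-yl)silyl]oxy}phenol A7.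

- Merits: the substitution pattern of the arene is fixed by construction, with the two ortho oxygens already differentiated. The conditions are neutral and thermal. In regiochemical certainty this road is at least as good as the chosen one.
- Weak points: no stereocentre is set. A8 must already hold C1 and C6 in the cis relation and must be made as an ynol ether at a hindered secondary carbon, so the stereochemical problem is only moved back. The [2+2] step is sensitive to bulk on the alkyne. After the annulation the route still needs O-methylation, desilylation, formylation, lactonisation and conversion of the protected hydroxymethyl group into the alkyne.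
- Comparison: the chosen plan obtains the same regiochemical certainty from the symmetry of 7 and an ortho-specific formylation, and it builds the stereocentres, which this road does not.

Key step: step 5

Assumptions:
- In systematic names the cyclohexene is a cyclohex-2-en-1-yl group whose locant 1 is C6 and locant 6 is C1 of the discussion. In benzo[c]chromenes 10 and 11, C6a is C1, C10a is C6 and C6 is Cb.
- Compounds 3 to 6 are expected as E/Z mixtures at both alkenes and are carried on as such, because neither geometry reaches the product. Names and SMILES show the E isomers.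
- Acetal 10 and lactol 11 are expected as mixtures at C6, which is left open in the SMILES and disappears in step 7.
- Which enantiomer of the phosphoric acid leads to the (6aS,10aS) series cannot be predicted safely. The one that gives this series is meant.

## Route

Step 1
Reactants: 1 hexane-2,5-dione; 2 triethyl phosphonoacetate
Product: 3 ethyl (2E)-3-methyl-6-oxohept-2-enoate
Conditions: 2, NaH, THF, 0 °C; then added to 1 (3 equiv), 0 °C to rt
Reagents that add atoms: none
Why: Horner–Wadsworth–Emmons olefination of a methyl ketone; adding the preformed sodium phosphonate to an excess of the symmetrical diketone favours mono-olefination, and the E/Z mixture is acceptable because this alkene geometry is reset in step 5.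

Step 2
Reactants: 3 ethyl (2E)-3-methyl-6-oxohept-2-enoate
Product: 4 ethyl (2E,6E)-7-methoxy-3,6-dimethylhepta-2,6-dienoate
Conditions: Ph3P(CH2OMe)Cl, NaHMDS, THF, −78 to 0 °C
Reagents that add atoms: (methoxymethyl)triphenylphosphonium chloride, COC[P+](c1ccccc1)(c1ccccc1)c1ccccc1.[Cl-]
Why: Wittig methoxymethylenation; the non-stabilised ylide adds to the ketone and leaves the conjugated ester alone, and the enol ether geometry is immaterial because it ends at the acetal carbon.

Step 3
Reactants: 4 ethyl (2E,6E)-7-methoxy-3,6-dimethylhepta-2,6-dienoate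
Product: 5 (2E,6E)-7-methoxy-3,6-dimethylhepta-2,6-dien-1-ol
Conditions: i-Bu2AlH, CH2Cl2, −78 °C; aq. Rochelle salt
Reagents that add atoms: none
Why: 1,2-reduction of the enoate with DIBAL-H at low temperature; the neutral tartrate work-up keeps the enol ether from hydrolysing.

Step 4
Reactants: 5 (2E,6E)-7-methoxy-3,6-dimethylhepta-2,6-dien-1-ol
Product: 6 (2E,6E)-7-methoxy-3,6-dimethylhepta-2,6-dienal
Conditions: MnO2 (activated, excess), CH2Cl2, rt
Reagents that add atoms: none
Why: allylic oxidation on the neutral MnO2 surface gives the enal without touching the acid-labile enol ether.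

Step 5
Reactants: 6 (2E,6E)-7-methoxy-3,6-dimethylhepta-2,6-dienal; 7 3,5-dimethoxyphenol
Product: 10 (6aS,10aS)-1,3,6-trimethoxy-6a,9-dimethyl-6a,7,8,10a-tetrahydro-6H-benzo[c]chromene, via 2H-chromene 8 (not isolated), via o-quinone methide 9 (not isolated)
Conditions: ethylenediammonium diacetate (5 mol %), 4 Å MS, PhMe, 60 °C; then 3,3′-bis(2,4,6-triisopropylphenyl)-1,1′-binaphthyl-2,2′-diyl hydrogen phosphate, TRIP (20 mol %, whichever enantiomer gives the 6aS,10aS acetal), −20 °C to rt
Reagents that add atoms: none
Why: Proposed new method: the diammonium acetate turns enal 6 into an iminium ion that the symmetrical phenol 7 attacks through an ortho carbon, and loss of the amine gives a vinyl o-quinone methide that rests as 2H-chromene 8 after oxa-six-electron closure (known chromenylation). The phosphoric acid, added in excess over the amine, reopens 8 to the hydrogen-bonded o-quinone methide 9 (at the limit a phosphate-paired hydroxyaryl pentadienyl cation); opening and closing are reversible, so the C4=C5 bond can take up the cis geometry, and only that isomer places the enol ether within reach of C6. The enol ether then adds across O=C8a–C8=C6 in an inverse-demand hetero-[4+2] reaction that should be concerted but asynchronous: the carbocycle closes by 6-exo attack of the enol ether β-carbon C1 on C6, and the pyran closes by capture of the developing oxocarbenium carbon Cb by the quinone methide oxygen, also six-membered. The closest known reactions are the condensation of citral with resorcinols to cis-fused tetrahydrobenzo[c]chromenes and the phosphoric-acid-catalysed [4+2] additions of o-quinone methides to vinyl ethers; joining them into one enantioselective domino with a tethered enol ether has no precedent. C1 and C6 are created together: in the geometry released from the chromene the dienyl chain of 9 is syn to the carbonyl oxygen, and from there the four-atom tether can reach only the transition state that leads to the cis-fused bicycle (aryl cis to Cb, CH3 trans), while the enol ether geometry affects only the acetal carbon. The absolute configuration must come from the chiral phosphate, which holds the quinone methide oxygen by a hydrogen bond and shields one face of C6. The step needs ortho C-alkylation, secured by the equivalence of the two ortho positions of 7 and by the reversibility of para attack, which cannot cyclise, and it needs the enol ether to survive until the cycloaddition, for which the molecular sieves remove the water of condensation.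

Step 6
Reactants: 10 (6aS,10aS)-1,3,6-trimethoxy-6a,9-dimethyl-6a,7,8,10a-tetrahydro-6H-benzo[c]chromene
Product: 11 (6aS,10aS)-1,3-dimethoxy-6a,9-dimethyl-6a,7,8,10a-tetrahydro-6H-benzo[c]chromen-6-ol
Conditions: 1 M aq. HCl, THF, 0 °C to rt
Reagents that add atoms: water, O
Why: acid hydrolysis of the mixed aryl methyl acetal through the cyclic oxocarbenium ion; C6a has no hydrogen and C10a is not involved, so both stereocentres stay untouched, and dilute acid leaves the trisubstituted alkene alone.

Step 7
Reactants: 11 (6aS,10aS)-1,3-dimethoxy-6a,9-dimethyl-6a,7,8,10a-tetrahydro-6H-benzo[c]chromen-6-ol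
Product: 12 2-[(1R,6S)-6-ethynyl-3,6-dimethylcyclohex-2-en-1-yl]-3,5-dimethoxyphenol
Conditions: MeC(O)C(N2)P(O)(OMe)2, K2CO3, MeOH, 0 °C to rt
Reagents that add atoms: dimethyl (1-diazo-2-oxopropyl)phosphonate, COP(=O)(OC)C(=[N+]=[N-])C(C)=O
Why: Ohira–Bestmann (Seyferth–Gilbert) homologation; in basic methanol the aryl hemiacetal opens to phenoxide and aldehyde, the diazophosphonate anion adds, and loss of dimethyl phosphate and N2 with 1,2-hydride shift gives the terminal alkyne, while the quaternary α-carbon cannot epimerise.

Step 8
Reactants: 12 2-[(1R,6S)-6-ethynyl-3,6-dimethylcyclohex-2-en-1-yl]-3,5-dimethoxyphenol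
Product: 13 3-[(1R,6S)-6-ethynyl-3,6-dimethylcyclohex-2-en-1-yl]-2-hydroxy-4,6-dimethoxybenzaldehyde
Conditions: MgCl2, Et3N, (CH2O)n, MeCN, reflux; dil. HCl work-up
Reagents that add atoms: paraformaldehyde (source of formaldehyde), C=O
Why: magnesium-mediated ortho-formylation (Casnati–Skattebøl type); the magnesium phenoxide delivers formaldehyde to the one free ortho carbon and a second formaldehyde oxidises the benzylic alkoxide by hydride transfer, while the para position between the methoxy groups cannot be reached by this chelated path.

Step 9
Reactants: 13 3-[(1R,6S)-6-ethynyl-3,6-dimethylcyclohex-2-en-1-yl]-2-hydroxy-4,6-dimethoxybenzaldehyde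
Product: 14 8-[(1R,6S)-6-ethynyl-3,6-dimethylcyclohex-2-en-1-yl]-5,7-dimethoxy-2H-chromen-2-one
Conditions: Ph3P=CHCO2Et, PhNEt2, reflux
Reagents that add atoms: ethyl (triphenylphosphoranylidene)acetate, CCOC(=O)C=P(c1ccccc1)(c1ccccc1)c1ccccc1
Why: Wittig olefination of the salicylaldehyde followed, at the reflux temperature of N,N-diethylaniline, by E/Z equilibration and lactonisation with loss of ethanol, the standard entry to 8-substituted 5,7-dialkoxycoumarins; a [3,3] shift of the 1,5-enyne is excluded because it would place an allene in a six-membered ring.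

Step 10
Reactants: 15 5,7-dimethoxy-2H-chromen-2-one
Product: 16 8-iodo-5,7-dimethoxy-2H-chromen-2-one
Conditions: NIS, CF3CO2H (cat.), MeCN, rt
Reagents that add atoms: N-iodosuccinimide, O=C1CCC(=O)N1I
Why: electrophilic aromatic iodination; C8 is para to the 5-methoxy group, ortho to the 7-methoxy group and the ring oxygen, and less crowded than C6 between two methoxy groups, and the deactivated C3=C4 bond should not compete under acid catalysis.

Step 11
Reactants: 14 8-[(1R,6S)-6-ethynyl-3,6-dimethylcyclohex-2-en-1-yl]-5,7-dimethoxy-2H-chromen-2-one; 16 8-iodo-5,7-dimethoxy-2H-chromen-2-one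
Product: 17 8-[(1R,6S)-6-[(5,7-dimethoxy-2-oxo-2H-chromen-8-yl)ethynyl]-3,6-dimethylcyclohex-2-en-1-yl]-5,7-dimethoxy-2H-chromen-2-one
Conditions: Pd(PPh3)2Cl2 (5 mol %), CuI (10 mol %), Et3N, DMF, 50 °C
Reagents that add atoms: none
Why: Sonogashira coupling; gentle heating helps oxidative addition of the electron-rich iodide to zerovalent palladium, and the phenol that could cyclise onto the alkyne is already tied up in the lactone.

Step 12
Reactants: 17 8-[(1R,6S)-6-[(5,7-dimethoxy-2-oxo-2H-chromen-8-yl)ethynyl]-3,6-dimethylcyclohex-2-en-1-yl]-5,7-dimethoxy-2H-chromen-2-one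
Product: 18 8-[(1R,6R)-6-[(Z)-2-(5,7-dimethoxy-2-oxo-2H-chromen-8-yl)ethenyl]-3,6-dimethylcyclohex-2-en-1-yl]-5,7-dimethoxy-2H-chromen-2-one
Conditions: H2 (1 atm), Pd/CaCO3 poisoned with Pb(OAc)2 (Lindlar catalyst), quinoline, EtOAc, rt
Reagents that add atoms: none
Why: Lindlar semihydrogenation; syn-addition of one equivalent of H2 on the poisoned palladium surface gives the Z-alkene, the conjugated coumarin C3=C4 bonds and the trisubstituted ring alkene are much slower on this catalyst, and the stereocentres are not involved (the descriptor at the quaternary carbon changes from S to R only through the priority rules).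

## Compound list

1 | hexane-2,5-dione | CC(=O)CCC(C)=O | starting material
2 | triethyl phosphonoacetate | CCOC(=O)CP(=O)(OCC)OCC | starting material
3 | ethyl (2E)-3-methyl-6-oxohept-2-enoate | CCOC(=O)/C=C(\C)CCC(C)=O | intermediate
4 | ethyl (2E,6E)-7-methoxy-3,6-dimethylhepta-2,6-dienoate | CCOC(=O)/C=C(\C)CC/C(C)=C/OC | intermediate
5 | (2E,6E)-7-methoxy-3,6-dimethylhepta-2,6-dien-1-ol | OC/C=C(\C)CC/C(C)=C/OC | intermediate
6 | (2E,6E)-7-methoxy-3,6-dimethylhepta-2,6-dienal | O=C/C=C(\C)CC/C(C)=C/OC | intermediate
7 | 3,5-dimethoxyphenol | COc1cc(O)cc(OC)c1 | starting material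
8 | 5,7-dimethoxy-2-[(3E)-4-methoxy-3-methylbut-3-en-1-yl]-2-methyl-2H-chromene (racemic at C2; not isolated) | CO/C=C(\C)CCC1(C)C=Cc2c(OC)cc(OC)cc2O1 | intermediate
9 | (6Z)-6-[(2Z,6E)-7-methoxy-3,6-dimethylhepta-2,6-dien-1-ylidene]-3,5-dimethoxycyclohexa-2,4-dien-1-one (not isolated) | CO/C=C(\C)CC/C(C)=C\C=C1/C(=O)C=C(OC)C=C1OC | intermediate
10 | (6aS,10aS)-1,3,6-trimethoxy-6a,9-dimethyl-6a,7,8,10a-tetrahydro-6H-benzo[c]chromene (both C6 anomers) | COC1Oc2cc(OC)cc(OC)c2[C@@H]2C=C(C)CC[C@]12C | intermediate
11 | (6aS,10aS)-1,3-dimethoxy-6a,9-dimethyl-6a,7,8,10a-tetrahydro-6H-benzo[c]chromen-6-ol (both C6 anomers) | OC1Oc2cc(OC)cc(OC)c2[C@@H]2C=C(C)CC[C@]12C | intermediate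
12 | 2-[(1R,6S)-6-ethynyl-3,6-dimethylcyclohex-2-en-1-yl]-3,5-dimethoxyphenol | C#C[C@@]1(C)CCC(C)=C[C@H]1c1c(O)cc(OC)cc1OC | intermediate
13 | 3-[(1R,6S)-6-ethynyl-3,6-dimethylcyclohex-2-en-1-yl]-2-hydroxy-4,6-dimethoxybenzaldehyde | C#C[C@@]1(C)CCC(C)=C[C@H]1c1c(O)c(C=O)c(OC)cc1OC | intermediate
14 | 8-[(1R,6S)-6-ethynyl-3,6-dimethylcyclohex-2-en-1-yl]-5,7-dimethoxy-2H-chromen-2-one | C#C[C@@]1(C)CCC(C)=C[C@H]1c1c(OC)cc(OC)c2ccc(=O)oc12 | intermediate
15 | 5,7-dimethoxy-2H-chromen-2-one (5,7-dimethoxycoumarin) | COc1cc(OC)c2ccc(=O)oc2c1 | starting material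
16 | 8-iodo-5,7-dimethoxy-2H-chromen-2-one | COc1cc(OC)c2ccc(=O)oc2c1I | intermediate
17 | 8-[(1R,6S)-6-[(5,7-dimethoxy-2-oxo-2H-chromen-8-yl)ethynyl]-3,6-dimethylcyclohex-2-en-1-yl]-5,7-dimethoxy-2H-chromen-2-one | COc1cc(OC)c2ccc(=O)oc2c1C#C[C@@]1(C)CCC(C)=C[C@H]1c1c(OC)cc(OC)c2ccc(=O)oc12 | intermediate
18 | 8-[(1R,6R)-6-[(Z)-2-(5,7-dimethoxy-2-oxo-2H-chromen-8-yl)ethenyl]-3,6-dimethylcyclohex-2-en-1-yl]-5,7-dimethoxy-2H-chromen-2-one | COc1cc(OC)c2ccc(=O)oc2c1/C=C\[C@@]1(C)CCC(C)=C[C@H]1c1c(OC)cc(OC)c2ccc(=O)oc12 | target

## Step count and weak points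

Total: 12 steps. Longest linear sequence: 11 steps (steps 1 to 9, 11 and 12, from hexane-2,5-dione 1); step 10 is a one-step branch.

**Step 5 (key step).** The most likely failures are these:
- protonation of the enol ether, or of the chromene C3=C4 bond, by the acid before productive ring opening, which would lead to hydrolysis or to bridged cyclisation;
- neutralisation of the acid by the amine;
- loose ion pairing with poor facial selectivity.

The fallback gives up asymmetric catalysis and uses known steps only. It sets out from 6 and 7. Ethylenediammonium diacetate (10 mol %) in toluene at 110 °C gives chromene 8, which is isolated. Heating 8 alone in xylene at 140 °C should then give the cis-fused acetal as a racemate by two established thermal events: valence isomerisation of the 2H-chromene to the o-quinone methide, and uncatalysed [4+2] addition of an o-quinone methide to an enol ether. The racemate is 10 together with (6aR,10aR)-1,3,6-trimethoxy-6a,9-dimethyl-6a,7,8,10a-tetrahydro-6H-benzo[c]chromene F1. Steps 6 and 7 carried out on the racemate give 11 with (6aR,10aR)-1,3-dimethoxy-6a,9-dimethyl-6a,7,8,10a-tetrahydro-6H-benzo[c]chromen-6-ol F2, and then 12 with 2-[(1S,6R)-6-ethynyl-3,6-dimethylcyclohex-2-en-1-yl]-3,5-dimethoxyphenol F3. Acylation with (S)-1-phenylethyl isocyanate (Et3N, CH2Cl2) gives the diastereomers 2-[(1R,6S)-6-ethynyl-3,6-dimethylcyclohex-2-en-1-yl]-3,5-dimethoxyphenyl N-[(1S)-1-phenylethyl]carbamate F4 and 2-[(1S,6R)-6-ethynyl-3,6-dimethylcyclohex-2-en-1-yl]-3,5-dimethoxyphenyl N-[(1S)-1-phenylethyl]carbamate F5. These are separated by chromatography or crystallisation. K2CO3 in MeOH cleaves F4 to 12, where the route is rejoined.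

**Step 7.** The aldehyde is neopentylic and sits mostly as its lactol, so the homologation may be slow. In that case the phenoxide may fragment by retro-Michael cleavage of the C6–C1 bond, which would erode the stereochemical integrity. The fallback sets out from 11. A Wittig reaction with the ylide from (chloromethyl)triphenylphosphonium chloride and NaHMDS (THF, −78 to 0 °C, with an extra equivalent of base for the phenol) gives 2-[(1R,6S)-6-(2-chloroethenyl)-3,6-dimethylcyclohex-2-en-1-yl]-3,5-dimethoxyphenol F6 as an E/Z mixture. Dehydrochlorination with n-BuLi (3 equiv, THF, −78 °C) gives 12, where the route is rejoined.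

**Step 12.** The alkyne lies between a quaternary carbon and a di-ortho-substituted arene. Hydrogen uptake may therefore be slow, and forcing it risks over-reduction, reduction of the coumarin C3=C4 bonds, or Z to E isomerisation on the metal. The fallback sets out from 14 and uses 16 in a different way. Rhodium-catalysed trans-hydroboration of the terminal alkyne (pinacolborane, [Rh(cod)Cl]2, P(i-Pr)3, Et3N, cyclohexane, rt) should give 8-[(1R,6R)-3,6-dimethyl-6-[(Z)-2-(4,4,5,5-tetramethyl-1,3,2-dioxaborolan-2-yl)ethenyl]cyclohex-2-en-1-yl]-5,7-dimethoxy-2H-chromen-2-one F12. Suzuki–Miyaura coupling of F12 with 16 (Pd(dppf)Cl2, K3PO4, dioxane/H2O, 60 °C) proceeds with retention of the alkene geometry and arrives directly at 18.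

**Step 9.** Thermal stress near 215 °C may degrade the terminal alkyne, and the bulky group next to the phenol may slow the lactonisation. The fallback sets out from 13. The Wittig reaction at 80 °C in toluene stops at ethyl (2E)-3-{3-[(1R,6S)-6-ethynyl-3,6-dimethylcyclohex-2-en-1-yl]-2-hydroxy-4,6-dimethoxyphenyl}prop-2-enoate F7. Irradiation at 365 nm in MeCN isomerises the alkene, and the Z isomer lactonises spontaneously to 14, where the route is rejoined.

**Step 10.** The regioselectivity may leak towards C6, or towards C3 of the pyranone, which would give isomeric iodides that are hard to separate. The fallback sets out from 7 and fixes the position of iodine by a directing group: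
- Carbamoylation (ClC(O)NEt2, NaH, THF) gives 3,5-dimethoxyphenyl N,N-diethylcarbamate F8.
- Directed ortho-metalation (s-BuLi, TMEDA, THF, −78 °C) and quenching with I2 gives 2-iodo-3,5-dimethoxyphenyl N,N-diethylcarbamate F9; both positions ortho to the carbamate are equivalent.
- Hydrolysis (NaOH, EtOH, reflux) gives 2-iodo-3,5-dimethoxyphenol F10.
- The formylation of step 8 gives 2-hydroxy-3-iodo-4,6-dimethoxybenzaldehyde F11.
- The Wittig lactonisation of step 9 gives 16, where the route is rejoined.

## Further compounds

F1 | step 5 | (6aR,10aR)-1,3,6-trimethoxy-6a,9-dimethyl-6a,7,8,10a-tetrahydro-6H-benzo[c]chromene | COC1Oc2cc(OC)cc(OC)c2[C@H]2C=C(C)CC[C@@]12C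
F2 | step 5 | (6aR,10aR)-1,3-dimethoxy-6a,9-dimethyl-6a,7,8,10a-tetrahydro-6H-benzo[c]chromen-6-ol | OC1Oc2cc(OC)cc(OC)c2[C@H]2C=C(C)CC[C@@]12C
F3 | step 5 | 2-[(1S,6R)-6-ethynyl-3,6-dimethylcyclohex-2-en-1-yl]-3,5-dimethoxyphenol | C#C[C@]1(C)CCC(C)=C[C@@H]1c1c(O)cc(OC)cc1OC
F4 | step 5 | 2-[(1R,6S)-6-ethynyl-3,6-dimethylcyclohex-2-en-1-yl]-3,5-dimethoxyphenyl N-[(1S)-1-phenylethyl]carbamate | C#C[C@@]1(C)CCC(C)=C[C@H]1c1c(OC(=O)N[C@@H](C)c2ccccc2)cc(OC)cc1OC
F5 | step 5 | 2-[(1S,6R)-6-ethynyl-3,6-dimethylcyclohex-2-en-1-yl]-3,5-dimethoxyphenyl N-[(1S)-1-phenylethyl]carbamate | C#C[C@]1(C)CCC(C)=C[C@@H]1c1c(OC(=O)N[C@@H](C)c2ccccc2)cc(OC)cc1OC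
F6 | step 7 | 2-[(1R,6S)-6-(2-chloroethenyl)-3,6-dimethylcyclohex-2-en-1-yl]-3,5-dimethoxyphenol (E/Z mixture) | ClC=C[C@@]1(C)CCC(C)=C[C@H]1c1c(O)cc(OC)cc1OC
F7 | step 9 | ethyl (2E)-3-{3-[(1R,6S)-6-ethynyl-3,6-dimethylcyclohex-2-en-1-yl]-2-hydroxy-4,6-dimethoxyphenyl}prop-2-enoate | C#C[C@@]1(C)CCC(C)=C[C@H]1c1c(O)c(/C=C/C(=O)OCC)c(OC)cc1OC
F8 | step 10 | 3,5-dimethoxyphenyl N,N-diethylcarbamate | CCN(CC)C(=O)Oc1cc(OC)cc(OC)c1
F9 | step 10 | 2-iodo-3,5-dimethoxyphenyl N,N-diethylcarbamate | CCN(CC)C(=O)Oc1cc(OC)cc(OC)c1I
F10 | step 10 | 2-iodo-3,5-dimethoxyphenol | Oc1cc(OC)cc(OC)c1I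
F11 | step 10 | 2-hydroxy-3-iodo-4,6-dimethoxybenzaldehyde | O=Cc1c(O)c(I)c(OC)cc1OC
F12 | step 12 | 8-[(1R,6R)-3,6-dimethyl-6-[(Z)-2-(4,4,5,5-tetramethyl-1,3,2-dioxaborolan-2-yl)ethenyl]cyclohex-2-en-1-yl]-5,7-dimethoxy-2H-chromen-2-one | CC1(C)OB(/C=C\[C@@]2(C)CCC(C)=C[C@H]2c2c(OC)cc(OC)c3ccc(=O)oc23)OC1(C)C
A1 | alternative 1 | 8-[(1R,6S)-3,6-dimethyl-6-{[tri(propan-2-yl)silyl]ethynyl}cyclohex-2-en-1-yl]-5,7-dimethoxy-2H-chromen-2-one | CC(C)[Si](C(C)C)(C(C)C)C#C[C@@]1(C)CCC(C)=C[C@H]1c1c(OC)cc(OC)c2ccc(=O)oc12
A2 | alternative 1 | (3R,6S)-3-methoxy-3,6-dimethyl-6-{[tri(propan-2-yl)silyl]ethynyl}cyclohex-1-ene | CO[C@]1(C)CC[C@](C)(C#C[Si](C(C)C)(C(C)C)C(C)C)C=C1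
A3 | alternative 1 | 5-methoxy-2-oxo-8-(trimethylsilyl)-2H-chromen-7-yl trifluoromethanesulfonate | COc1cc(OS(=O)(=O)C(F)(F)F)c([Si](C)(C)C)c2oc(=O)ccc12
A4 | alternative 2 | (6aS,10aS)-1,3-dimethoxy-9-methyl-6-oxo-10-(trimethylsilyl)-6a,7,10,10a-tetrahydro-6H-benzo[c]chromene-6a-carbaldehyde (either epimer at C10) | O=C[C@]12CC=C(C)C([Si](C)(C)C)[C@H]1c1c(OC)cc(OC)cc1OC2=O
A5 | alternative 2 | 5,7-dimethoxy-2-oxo-2H-chromene-3-carbaldehyde | COc1cc(OC)c2cc(C=O)c(=O)oc2c1
A6 | alternative 2 | (E)-trimethyl(2-methylbuta-1,3-dien-1-yl)silane | C=C/C(C)=C/[Si](C)(C)C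
A7 | alternative 3 | 2-[(1R,6S)-6-({[tert-butyl(dimethyl)silyl]oxy}methyl)-3,6-dimethylcyclohex-2-en-1-yl]-5-methoxy-3-{[tri(propan-2-yl)silyl]oxy}phenol | CC(C)(C)[Si](C)(C)OC[C@@]1(C)CCC(C)=C[C@H]1c1c(O)cc(OC)cc1O[Si](C(C)C)(C(C)C)C(C)C
A8 | alternative 3 | tert-butyl{[(1S,2R)-1,4-dimethyl-2-({[tri(propan-2-yl)silyl]oxy}ethynyl)cyclohex-3-en-1-yl]methoxy}dimethylsilane | CC(C)(C)[Si](C)(C)OC[C@@]1(C)CCC(C)=C[C@H]1C#CO[Si](C(C)C)(C(C)C)C(C)C
A9 | alternative 3 | 3-methoxycyclobut-2-en-1-one | COC1=CC(=O)C1
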